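**Asked, known.** The ash flask put 4 questions to me, and I had the ash and cedar readings to answer them.

| flask | J | Z | D | temperature | remark | time |
|---|---|---|---|---|---|---|
| ash | 0.50 M | 0.75 M | 2 M | 50 °C | the very flask that is asked about, followed so far |  |
| cedar | 0.50 M | 0.75 M | 2 M | 56 °C | run made earlier |  |
| flask | 0.50 M | 0.750 M | 2.00 M | 50 °C |  | 15 h |

| run | time / h | E / % | J / % |
|---|---|---|---|
| ash | 0.667 | 7 | 42 |
| ash | 2.00 | 33 | 10 |
| ash | 3.00 | 43 | 4 |
| ash | 5.00 | 53 | 0 |
| ash | 6.00 | 59 | 0 |
| ash | 10.0 | 65 | 0 |
| cedar | 0.667 | 15 | 29 |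
| cedar | 2.00 | 43 | 7 |
| cedar | 3.00 | 55 | 0 |
| cedar | 5.00 | 66 | 1 |
| cedar | 6.00 | 65 | 0 |
| cedar | 10.0 | 73 | 0 |

(standard deviation of a reading: 1.5 percentage points)

- Monday's: at 15 h raise the temperature by 10 K, then wait 30 h
- Friday's: at 15 h add Z, 50.0% of the amount charged, then wait 30 h
- Sunday's: at 15 h add J, 50.0% of the amount charged, then wait 30 h
- Tuesday's: change nothing and wait 30 h more

* E, in percent of the J first charged, at 15 h
* what to do for the largest gain in E; "none" if nothing gains more than 2 percentage points (Monday's / Friday's / Sunday's / Tuesday's / none)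
* E present, in percent of the J first charged, after Monday's
* E present, in percent of the J first charged, after Friday's

- percent here means J units held: one Xo counts as two
- what is said of E includes Qo
- Qo is a solid; its amount is given per volume of the solution
- additions leave the volume as it is
- what was read earlier has a scatter of 1.5 percentage points, one standard deviation
- what may be going on: J + D -> Q; D + Z -> G; Q + G -> E; 2 G -> X; J + E -> Xo; Qo <-> E

**The tail.** J and Z together claim 1.25 M of D against 2.00 M charged, so I set D aside and watched Z. Between 6.00 h and 10.0 h E climbed from 59% to 65%. Letting that climb go on at half the pace gave me 68.8% at 15 h. Waiting as long again for the same small step gave 72.5% for Monday's, heat aside.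

**Z cost.** Each E needs one G, so one Z, yet the Z charge over the E made was 2.31 at 10.0 h. Putting my first answer back in gave 2.18 Z per E. I call this the Z cost, the inverse of a selectivity; part of what exceeds one goes to the pairing of G into X, and part stands as G not yet spent.

**Friday's dose.** The dose is 0.375 M of Z, and the room, counting everything that isn't E as Q, is 0.156 M. At the Z cost the dose buys 0.172 M, more than the room.

**Weak link.** That cost was earned at a Z to J ratio of 1.50, but the dose meets a ratio of 2.40. Pairing goes with the square of c(G) and making E with c(G) times c(Q), so the waste per E scales with c(G)/c(Q). Going round again gave 2.89, hence 94.7% after Friday's, which was my choice.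

**The forecast.** It gave 70% now, 76% after Monday's and 86% after Friday's, and chose Friday's: “Fresh Z makes new G and converts much of the stranded Q”. Its Friday's figure stood lower than mine.

**The result.** The flask gave 72.7% now, 77.9% after Monday's and 95.8% after Friday's, and the best choice was Friday's. The last figure lies 9.8 percentage points above the forecast.

    J + D → Q (k = 0.0188 L mol⁻¹ min⁻¹, Ea = 56.0 kJ mol⁻¹)
    D + Z → G (k = 0.246 L mol⁻¹ min⁻¹, Ea = 56.0 kJ mol⁻¹)
    Q + G → E (k = 0.0134 L mol⁻¹ min⁻¹, Ea = 61.0 kJ mol⁻¹)
    2 G → X (k = 0.00430 L mol⁻¹ min⁻¹, Ea = 60.0 kJ mol⁻¹)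
    J + E → Xo (k = 0.0389 L mol⁻¹ min⁻¹, Ea = 86.0 kJ mol⁻¹)
    Qo ⇌ E, rate k6*(cs6 - [E]) while solid is left; crystals form when [E] > cs6 (solubility = 5.80 mM, k = 4.57 min⁻¹)
    (constants at 50 °C)

**Why dearer.** Tuesday's brought 4.9 points with no Z added, so of the 23 points gained under Friday's the dose itself bought 18 points, at 4.13 Z per E, dearer than my reforged 2.89. The cost exceeds one in part through the pairing of G into X: the run without that step reaches 95.8% of E at 15 h, against 72.7%. That pairing is also the largest single effect on what Friday's brings: without it the gain is 2.1 points, against 23 points.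

**Colder repeat.** In the repeat at 35 °C, 0.130 M of G was still alive at 15.0 h, so the Z cost on the rest of the Z promised 56.8% of E. The computed flask held 57.7%.

The earlier runs and the new flask stem from a simulated flask with constants of no real substance.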